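Count turnovers.

the same everywhere: substrate 20 mM; enzyme 0.035 mol%

| run | capture agent | remark | time |
|---|---|---|---|
| north-east | 1 mM | the very flask that is asked about, followed so far |  |
| south-east | 2 mM | run made earlier |  |
| flask | 1.00 mM |  | 8.0 d |

| run | time / h | product / % |
|---|---|---|
| north-east | 12.0 | 9.1 |
| north-east | 25.0 | 8.4 |
| north-east | 40.0 | 8.4 |
| north-east | 72.0 | 8.8 |
| north-east | 144 | 9.1 |
| south-east | 1.50 | 4.5 |
| south-east | 3.00 | 4.6 |
| south-east | 5.00 | 5.0 |
| south-east | 6.00 | 4.5 |
| south-east | 8.00 | 4.7 |

(readings scatter by 0.3 percentage points)

- Saturday's: at 8.0 d add enzyme, 100 % of the amount charged, then wait 15 d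
- Wednesday's: at 8.0 d add substrate, 50.0 % of the amount charged, then wait 15 d
- Thursday's: change nothing and wait 15 d more
- Sunday's: at 8.0 d take out 90 % of the product then present, then wait 15 d

- what is taken out of product is counted as made
- the numbers in the tables scatter by 0.3 percentage points (one standard deviation)
- additions bring no volume worth counting

- product, in percent of the substrate first charged, at 8.0 d
- the option that brings most further product ("none" if no option brings more than 2 percentage points) (Saturday's / Wednesday's / Thursday's / Sunday's / none)
- product present, with what was taken out counted in, in percent of the substrate first charged, after Wednesday's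
- product present, with what was taken out counted in, in percent of the substrate first charged, after Thursday's

Both runs go flat early: the north-east flask at a mean of 8.76 %, the south-east run at 4.66 %. In the north-east flask 91.2 % of the substrate stands unconverted, so running out of substrate is not what stops it. Dividing product by enzyme charged gives the turnover number, 250 in the north-east flask and 133 in the south-east run. Multiplying each by c(capture agent) gives 250 mM and 266 mM. Their mean, 258 mM, I call the allowance: turnover number times c(capture agent).

If the capture agent destroys the enzyme one for one, the whole enzyme charge of 0.00700 mM costs the north-east flask 0.700 % of its capture agent, so c(capture agent) stays within that share of its charge and the loss is pseudo-first-order. The south-east run is flat by its first reading, at 1.50 h, so I grant it at least 2 lifetimes by then. With half the capture agent, that grant gives the asked flask an estimated lifetime of at most 1.50 h. Its 8.0 d then hold 128 lifetimes, and on that count hardly any working enzyme remains.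

So I commit to 9.04 % now, with nothing further from waiting, substrate or removing product. Fresh enzyme at the same allowance gains about 9.04 %, against a bar of 2 percentage points.

The weak link is the loss of enzyme, since flat could mean a balance. But the two runs share their substrate charge, so a balance of substrate and product with the capture agent as bystander gives both runs one plateau, and the north-east flask reads twice as high as the south-east run.

The forecast says 8.8 %, Saturday's, 8.8 % after Wednesday's and 8.8 % after Thursday's, on the ground that “the capture agent kills the enzyme”. Its 8.8 % stands lower than my 9.04 %.

The flask gives 8.97 %. Saturday's brings 8.6 points, while Wednesday's, Thursday's and Sunday's bring 0 points, 0 points and 0 points, so the flask stands at 8.97 % after Wednesday's and 8.97 % after Thursday's.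

    substrate + enzyme ⇌ complex (K = 1880 L mol⁻¹, k = 189 L mol⁻¹ s⁻¹)
    capture agent + complex → trapped intermediate (k = 8.60 L mol⁻¹ s⁻¹)
    complex ⇌ enzyme + product (K = 0.0239 M, k = 2.25 s⁻¹)
    2 enzyme ⇌ resting dimer (K = 1.60 × 10⁵ L mol⁻¹, k = 9.12 L mol⁻¹ s⁻¹)

At 192 h the catalyst of this flask stands as trapped intermediate, 100 %, with complex at 0 %, enzyme at 0 % and resting dimer at 0 %. For the neighbouring flask with 0.14 mol% of enzyme, the allowance at the same c(capture agent) gives 36.2 %. That flask keeps 97 % of its capture agent and 67 % of its substrate, and it gives 33.4 % of product.

Readings and results are calculated from invented constants, and the scatter is random.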